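Ring B of the target, the 1,2-dihydronaphthalene ring C1–C2–C3–C4–C4a–C8a, holds an acrylate unit (C3=C4) wedged between aromatic carbon C4a of the catechol ring A and C2, which is the β-carbon of a 2-aryl-3-arylpropenoate spanning C1/C2. Ring B is therefore closed by a rhodium-catalysed formal [4+2] annulation: an ortho-boronated (E)-2,3-diarylacrylate and a propiolate ester give, by carborhodation and intramolecular conjugate addition, both C–C bonds, both ring stereocentres and the complete carbon skeleton in one operation. The two hydroxy-ester side chains of opposite configuration come from one (R)-alcohol, by acylation with retention and by Mitsunobu inversion.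

Key step: step 9

Remark on the structure: atoms are numbered as in 1,2-dihydronaphthalene (C1 = benzylic sp3 carbon with the ester, C2 = sp3 carbon with the aryl group, C3=C4 = alkene, ring A = C4a–C8a with oxygens on C7 and C8). The target is read as (1S,2S), i.e. 1,2-cis, with an (R)-configured hydroxy ester on the C1 carboxyl and an (S)-configured one on the C3 carboxyl.
Assumption: compounds 1, 4, 6, 7 and 12 are purchased.

Step 1
Reactants: 1 (2R)-3-(3,4-dihydroxyphenyl)-2-hydroxypropanoic acid ((R)-danshensu)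
Product: 2 methyl (2R)-3-(3,4-dihydroxyphenyl)-2-hydroxypropanoate
Conditions: H2SO4 (cat.), MeOH, 50 °C, argon
Reagents that add atoms: methanol, CO
Why: Fischer esterification, which does not touch the carbinol stereocentre.

Step 2
Reactants: 2 methyl (2R)-3-(3,4-dihydroxyphenyl)-2-hydroxypropanoate
Product: 3 methyl (2R)-3-[3,4-bis(benzyloxy)phenyl]-2-hydroxypropanoate
Conditions: BnBr (2.2 equiv), K2CO3 (2.5 equiv), acetone, 56 °C, argon
Reagents that add atoms: benzyl bromide, BrCc1ccccc1
Why: Williamson etherification; carbonate ionises only the two phenols, so the secondary alcohol stays free.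

Step 3
Reactants: 3 methyl (2R)-3-[3,4-bis(benzyloxy)phenyl]-2-hydroxypropanoate; 4 propiolic acid
Product: 5 methyl (2S)-3-[3,4-bis(benzyloxy)phenyl]-2-(prop-2-ynoyloxy)propanoate
Conditions: PPh3, DIAD, THF, −20 → 0 °C (3 and 4 added to the preformed betaine)
Reagents that add atoms: none
Why: Mitsunobu esterification with the strongly acidic alkynoic acid; SN2 displacement of the oxyphosphonium inverts the carbinol carbon from R to S.

Step 4
Reactants: 6 methyl (triphenylphosphoranylidene)acetate; 7 3,4-bis(benzyloxy)benzaldehyde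
Product: 9 methyl (2Z)-3-[3,4-bis(benzyloxy)phenyl]-2-bromoprop-2-enoate, via bromo ylide 8 (not isolated)
Conditions: NBS, CH2Cl2, −20 °C; then 7, K2CO3, 25 °C
Reagents that add atoms: N-bromosuccinimide, O=C1CCC(=O)N1Br
Why: Bromination of the stabilised ylide followed by Wittig olefination; the ester should end up trans to the aryl group, which places bromine cis to it (Z).

Step 5
Reactants: 9 methyl (2Z)-3-[3,4-bis(benzyloxy)phenyl]-2-bromoprop-2-enoate
Product: 10 (2Z)-3-[3,4-bis(benzyloxy)phenyl]-2-bromoprop-2-enoic acid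
Conditions: LiOH·H2O (1.5 equiv), THF/H2O, 0 → 25 °C; then 1 M HCl
Reagents that add atoms: lithium hydroxide, [Li+].[OH-]
Why: Saponification of an activated α-halo enoate, which is expected to outpace dehydrobromination under these mild conditions.

Step 6
Reactants: 10 (2Z)-3-[3,4-bis(benzyloxy)phenyl]-2-bromoprop-2-enoic acid; 3 methyl (2R)-3-[3,4-bis(benzyloxy)phenyl]-2-hydroxypropanoate
Product: 11 (2R)-3-[3,4-bis(benzyloxy)phenyl]-1-methoxy-1-oxopropan-2-yl (2Z)-3-[3,4-bis(benzyloxy)phenyl]-2-bromoprop-2-enoate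
Conditions: DCC, DMAP (cat.), CH2Cl2, 0 → 25 °C
Reagents that add atoms: none
Why: Steglich esterification; the C–O bond of the alcohol is not broken, so the R configuration is retained.

Step 7
Reactants: 12 1,2-bis(benzyloxy)-4-bromobenzene; 11 (2R)-3-[3,4-bis(benzyloxy)phenyl]-1-methoxy-1-oxopropan-2-yl (2Z)-3-[3,4-bis(benzyloxy)phenyl]-2-bromoprop-2-enoate
Product: 15 (2R)-3-[3,4-bis(benzyloxy)phenyl]-1-methoxy-1-oxopropan-2-yl (2E)-2-[2,3-bis(benzyloxy)-6-bromophenyl]-3-[3,4-bis(benzyloxy)phenyl]prop-2-enoate, via aryllithium 13 (not isolated), via arylzinc chloride 14 (not isolated)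
Conditions: LiN(iPr)2 (1.15 equiv), THF, −78 °C; ZnCl2 (1.3 equiv), −78 → 0 °C; then 11 (0.8 equiv), Pd(PPh3)4 (5 mol %), 25 → 50 °C
Reagents that add atoms: none
Why: Directed ortho-lithiation at the C–H flanked by Br and OBn, transmetalation to zinc, and Negishi coupling; zerovalent palladium should insert into the activated alkenyl C–Br bond well before the hindered, electron-rich aryl C–Br bond, and coupling with retention gives the (E)-acrylate with the two aryl groups cis.

Step 8
Reactants: 15 (2R)-3-[3,4-bis(benzyloxy)phenyl]-1-methoxy-1-oxopropan-2-yl (2E)-2-[2,3-bis(benzyloxy)-6-bromophenyl]-3-[3,4-bis(benzyloxy)phenyl]prop-2-enoate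
Product: 16 {3,4-bis(benzyloxy)-2-[(1E)-2-[3,4-bis(benzyloxy)phenyl]-1-({[(2R)-3-[3,4-bis(benzyloxy)phenyl]-1-methoxy-1-oxopropan-2-yl]oxy}carbonyl)ethenyl]phenyl}boronic acid
Conditions: Pd(OAc)2 (2 mol %), XPhos (4 mol %), B2(OH)4 (3 equiv), KOAc (3 equiv), EtOH, 80 °C; aqueous work-up, used without chromatography
Reagents that add atoms: tetrahydroxydiboron, OB(O)B(O)O
Why: Miyaura-type borylation of the aryl bromide with tetrahydroxydiboron, which gives the free boronic acid directly so that the next step can run without base.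

Step 9
Reactants: 16 {3,4-bis(benzyloxy)-2-[(1E)-2-[3,4-bis(benzyloxy)phenyl]-1-({[(2R)-3-[3,4-bis(benzyloxy)phenyl]-1-methoxy-1-oxopropan-2-yl]oxy}carbonyl)ethenyl]phenyl}boronic acid; 5 methyl (2S)-3-[3,4-bis(benzyloxy)phenyl]-2-(prop-2-ynoyloxy)propanoate
Product: 17 1-[(2R)-3-[3,4-bis(benzyloxy)phenyl]-1-methoxy-1-oxopropan-2-yl] 3-[(2S)-3-[3,4-bis(benzyloxy)phenyl]-1-methoxy-1-oxopropan-2-yl] (1S,2S)-7,8-bis(benzyloxy)-2-[3,4-bis(benzyloxy)phenyl]-1,2-dihydronaphthalene-1,3-dicarboxylate
Conditions: [Rh(OH)(binap)]2 (2.5 mol %) of the handedness that delivers the (1S,2S) product, 1,4-dioxane/H2O 10:1, 50 °C, argon, no added base; 5 (2 equiv) added over 6 h by syringe pump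
Reagents that add atoms: none
Why: Transmetalation of 16 to the hydroxorhodium catalyst gives an arylrhodium at C4a, which adds syn across the ynoate with the aryl carbon going to the ester-remote carbon (C4–C4a bond) and rhodium to the ester-bearing C3; this alkenylrhodium then adds to C2, the β-carbon of the tethered (E)-diarylacrylate (C3–C2 bond), and water cleaves the resulting rhodium enolate at C1, returning Rh–OH. The closest known reaction types are the rhodium-catalysed tandem carborhodation/conjugate-addition annulation of ortho-boronated cinnamates with alkynes to indenes and the hydroarylation of alkynoates by arylboronic acids, used here to close a six-membered ring. Ring B closes in the 6-endo-trig mode, the only one in which the alkenyl carbon meets the Michael terminus; the competing 5-exo attack at C1 is anti-Michael and would have to build a quaternary carbon. C2 is set by the BINAP ligand, which must deliver C3 to the Re face of C2 to give 2S (the sense of induction is to be established on the first run), and C1 follows from syn addition across the (E)-alkene and protonation of the enolate from the face away from the pseudo-axial C2 aryl group, both of which lead to the 1,2-cis (1S) arrangement. The step needs arene-to-C4 regiochemistry, secured by the ester polarisation of the alkyne, and chemoselectivity against oligomerisation of the terminal ynoate, addressed by phosphine ligation and slow addition; the (E)-geometry keeps the C2–H bond remote from rhodium, so no 1,4-rhodium shift can divert the arylrhodium.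

Step 10
Reactants: 17 1-[(2R)-3-[3,4-bis(benzyloxy)phenyl]-1-methoxy-1-oxopropan-2-yl] 3-[(2S)-3-[3,4-bis(benzyloxy)phenyl]-1-methoxy-1-oxopropan-2-yl] (1S,2S)-7,8-bis(benzyloxy)-2-[3,4-bis(benzyloxy)phenyl]-1,2-dihydronaphthalene-1,3-dicarboxylate
Product: 18 1-[(2R)-3-(3,4-dihydroxyphenyl)-1-methoxy-1-oxopropan-2-yl] 3-[(2S)-3-(3,4-dihydroxyphenyl)-1-methoxy-1-oxopropan-2-yl] (1S,2S)-2-(3,4-dihydroxyphenyl)-7,8-dihydroxy-1,2-dihydronaphthalene-1,3-dicarboxylate (CNP0237075.1)
Conditions: BCl3 (1 M in CH2Cl2, excess), pentamethylbenzene (excess), CH2Cl2, −78 °C; quench with MeOH/CHCl3 at −78 °C; reversed-phase purification under argon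
Reagents that add atoms: none
Why: Lewis-acid debenzylation of aryl benzyl ethers with a non-Lewis-basic cation scavenger; at −78 °C it should spare the esters, the C3=C4 alkene and the epimerisable C1 centre, which hydrogenolysis or basic conditions would endanger.

Compound list
1 | (2R)-3-(3,4-dihydroxyphenyl)-2-hydroxypropanoic acid ((R)-danshensu) | OC(=O)[C@H](O)Cc1ccc(O)c(O)c1 | starting material
2 | methyl (2R)-3-(3,4-dihydroxyphenyl)-2-hydroxypropanoate | COC(=O)[C@H](O)Cc1ccc(O)c(O)c1 | intermediate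
3 | methyl (2R)-3-[3,4-bis(benzyloxy)phenyl]-2-hydroxypropanoate | COC(=O)[C@H](O)Cc1ccc(OCc2ccccc2)c(OCc2ccccc2)c1 | intermediate
4 | propiolic acid (prop-2-ynoic acid) | C#CC(=O)O | starting material
5 | methyl (2S)-3-[3,4-bis(benzyloxy)phenyl]-2-(prop-2-ynoyloxy)propanoate | COC(=O)[C@H](Cc1ccc(OCc2ccccc2)c(OCc2ccccc2)c1)OC(=O)C#C | intermediate
6 | methyl (triphenylphosphoranylidene)acetate | COC(=O)C=P(c1ccccc1)(c1ccccc1)c1ccccc1 | starting material
7 | 3,4-bis(benzyloxy)benzaldehyde | O=Cc1ccc(OCc2ccccc2)c(OCc2ccccc2)c1 | starting material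
8 | methyl bromo(triphenylphosphoranylidene)acetate (bromo ylide) | COC(=O)C(Br)=P(c1ccccc1)(c1ccccc1)c1ccccc1 | intermediate
9 | methyl (2Z)-3-[3,4-bis(benzyloxy)phenyl]-2-bromoprop-2-enoate | COC(=O)/C(Br)=C/c1ccc(OCc2ccccc2)c(OCc2ccccc2)c1 | intermediate
10 | (2Z)-3-[3,4-bis(benzyloxy)phenyl]-2-bromoprop-2-enoic acid | OC(=O)/C(Br)=C/c1ccc(OCc2ccccc2)c(OCc2ccccc2)c1 | intermediate
11 | (2R)-3-[3,4-bis(benzyloxy)phenyl]-1-methoxy-1-oxopropan-2-yl (2Z)-3-[3,4-bis(benzyloxy)phenyl]-2-bromoprop-2-enoate | COC(=O)[C@@H](Cc1ccc(OCc2ccccc2)c(OCc2ccccc2)c1)OC(=O)/C(Br)=C/c1ccc(OCc2ccccc2)c(OCc2ccccc2)c1 | intermediate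
12 | 1,2-bis(benzyloxy)-4-bromobenzene | Brc1ccc(OCc2ccccc2)c(OCc2ccccc2)c1 | starting material
13 | [2,3-bis(benzyloxy)-6-bromophenyl]lithium (aryllithium) | [Li]c1c(Br)ccc(OCc2ccccc2)c1OCc1ccccc1 | intermediate
14 | [2,3-bis(benzyloxy)-6-bromophenyl]zinc chloride (arylzinc chloride) | Cl[Zn]c1c(Br)ccc(OCc2ccccc2)c1OCc1ccccc1 | intermediate
15 | (2R)-3-[3,4-bis(benzyloxy)phenyl]-1-methoxy-1-oxopropan-2-yl (2E)-2-[2,3-bis(benzyloxy)-6-bromophenyl]-3-[3,4-bis(benzyloxy)phenyl]prop-2-enoate | COC(=O)[C@@H](Cc1ccc(OCc2ccccc2)c(OCc2ccccc2)c1)OC(=O)/C(=C/c1ccc(OCc2ccccc2)c(OCc2ccccc2)c1)c1c(Br)ccc(OCc2ccccc2)c1OCc1ccccc1 | intermediate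
16 | {3,4-bis(benzyloxy)-2-[(1E)-2-[3,4-bis(benzyloxy)phenyl]-1-({[(2R)-3-[3,4-bis(benzyloxy)phenyl]-1-methoxy-1-oxopropan-2-yl]oxy}carbonyl)ethenyl]phenyl}boronic acid | COC(=O)[C@@H](Cc1ccc(OCc2ccccc2)c(OCc2ccccc2)c1)OC(=O)/C(=C/c1ccc(OCc2ccccc2)c(OCc2ccccc2)c1)c1c(B(O)O)ccc(OCc2ccccc2)c1OCc1ccccc1 | intermediate
17 | 1-[(2R)-3-[3,4-bis(benzyloxy)phenyl]-1-methoxy-1-oxopropan-2-yl] 3-[(2S)-3-[3,4-bis(benzyloxy)phenyl]-1-methoxy-1-oxopropan-2-yl] (1S,2S)-7,8-bis(benzyloxy)-2-[3,4-bis(benzyloxy)phenyl]-1,2-dihydronaphthalene-1,3-dicarboxylate | COC(=O)[C@H](Cc1ccc(OCc2ccccc2)c(OCc2ccccc2)c1)OC(=O)C1=Cc2ccc(OCc3ccccc3)c(OCc3ccccc3)c2[C@@H](C(=O)O[C@H](Cc2ccc(OCc3ccccc3)c(OCc3ccccc3)c2)C(=O)OC)[C@H]1c1ccc(OCc2ccccc2)c(OCc2ccccc2)c1 | intermediate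
18 | 1-[(2R)-3-(3,4-dihydroxyphenyl)-1-methoxy-1-oxopropan-2-yl] 3-[(2S)-3-(3,4-dihydroxyphenyl)-1-methoxy-1-oxopropan-2-yl] (1S,2S)-2-(3,4-dihydroxyphenyl)-7,8-dihydroxy-1,2-dihydronaphthalene-1,3-dicarboxylate | COC(=O)[C@H](Cc1ccc(O)c(O)c1)OC(=O)C1=Cc2ccc(O)c(O)c2[C@@H](C(=O)O[C@H](Cc2ccc(O)c(O)c2)C(=O)OC)[C@H]1c1ccc(O)c(O)c1 | target

Total step count: 10. Longest linear sequence: 7 steps (steps 4, 5, 6, 7, 8, 9, 10; equally 1, 2, 6, 7, 8, 9, 10).

Steps most likely to fail

Step 9. The terminal ynoate may oligomerise or protonate the arylrhodium (protodeboronation) faster than it is carborhodated. The alkenylrhodium may also be protonated, or close in the exo mode, before the endo conjugate addition, and facial discrimination at C2 or the cis outcome at C1 may be poor. The fallback sets out from 16 and comes back at 17, forming the two ring bonds in separate steps. ipso-Iodination of 16 with N-iodosuccinimide (MeCN, 25 °C) gives the aryl iodide F1. Sonogashira coupling of F1 with alkyne 5 (PdCl2(PPh3)2, CuI, K2CO3, THF, 25 °C, slow addition of 5) gives the aryl ynoate F2. Conjugate reduction of F2 with the copper hydride [(Ph3P)CuH]6 (toluene, −40 → 0 °C) places hydride on C4; the copper allenolate then closes ring B by Michael addition of C3 to C2, and quenching the C1 enolate with a hindered phenol should favour the cis ester 17. The C2 epimer would have to be removed by chromatography, or a chiral bisphosphine on copper used.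

Step 7. Transmetalation and reductive elimination at the doubly ortho-substituted arylzinc may be slow, which would allow insertion of palladium into the aryl C–Br bond, homocoupling or erosion of the alkene geometry. The fallback sets out from 12 (through aryllithium 13) and comes back at 15, building the acrylate by condensation instead of cross-coupling. Opening of ethylene oxide by 13 (BF3·OEt2, THF, −78 °C) gives the 2-arylethanol F3. Oxidation with TEMPO/PhI(OAc)2 in MeCN/H2O gives the arylacetic acid F4. Perkin condensation of F4 with aldehyde 7 (Ac2O, Et3N, 110 °C) gives the (E)-2,3-diarylacrylic acid F5 with the aryl groups cis. Yamaguchi esterification of F5 with alcohol 3 (2,4,6-trichlorobenzoyl chloride, Et3N, then DMAP, toluene) gives 15 with retention at the carbinol carbon.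

Step 8. The arylpalladium intermediate may attack the cis-disposed aryl ring (intramolecular C–H arylation to a phenanthrene) or be reduced instead of borylated, and the hindered boronic acid may protodeboronate on isolation. The fallback sets out from 15 and comes back at 16 without palladium. n-BuLi is added at −100 °C to a THF/toluene solution of 15 and B(OiPr)3 (in situ quench), so that bromine–lithium exchange and capture by the borate outrun attack on the esters. This gives the lithium aryl(triisopropoxy)borate F6, which is hydrolysed with aqueous NH4Cl to 16.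

Further compounds
F1 | step 9 | (2R)-3-[3,4-bis(benzyloxy)phenyl]-1-methoxy-1-oxopropan-2-yl (2E)-2-[2,3-bis(benzyloxy)-6-iodophenyl]-3-[3,4-bis(benzyloxy)phenyl]prop-2-enoate | COC(=O)[C@@H](Cc1ccc(OCc2ccccc2)c(OCc2ccccc2)c1)OC(=O)/C(=C/c1ccc(OCc2ccccc2)c(OCc2ccccc2)c1)c1c(I)ccc(OCc2ccccc2)c1OCc1ccccc1
F2 | step 9 | (2S)-3-[3,4-bis(benzyloxy)phenyl]-1-methoxy-1-oxopropan-2-yl 3-{3,4-bis(benzyloxy)-2-[(1E)-2-[3,4-bis(benzyloxy)phenyl]-1-({[(2R)-3-[3,4-bis(benzyloxy)phenyl]-1-methoxy-1-oxopropan-2-yl]oxy}carbonyl)ethenyl]phenyl}prop-2-ynoate | COC(=O)[C@@H](Cc1ccc(OCc2ccccc2)c(OCc2ccccc2)c1)OC(=O)/C(=C/c1ccc(OCc2ccccc2)c(OCc2ccccc2)c1)c1c(C#CC(=O)O[C@@H](Cc2ccc(OCc3ccccc3)c(OCc3ccccc3)c2)C(=O)OC)ccc(OCc2ccccc2)c1OCc1ccccc1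
F3 | step 7 | 2-[2,3-bis(benzyloxy)-6-bromophenyl]ethan-1-ol | OCCc1c(Br)ccc(OCc2ccccc2)c1OCc1ccccc1
F4 | step 7 | 2-[2,3-bis(benzyloxy)-6-bromophenyl]acetic acid | OC(=O)Cc1c(Br)ccc(OCc2ccccc2)c1OCc1ccccc1
F5 | step 7 | (2E)-2-[2,3-bis(benzyloxy)-6-bromophenyl]-3-[3,4-bis(benzyloxy)phenyl]prop-2-enoic acid | OC(=O)/C(=C/c1ccc(OCc2ccccc2)c(OCc2ccccc2)c1)c1c(Br)ccc(OCc2ccccc2)c1OCc1ccccc1
F6 | step 8 | lithium {3,4-bis(benzyloxy)-2-[(1E)-2-[3,4-bis(benzyloxy)phenyl]-1-({[(2R)-3-[3,4-bis(benzyloxy)phenyl]-1-methoxy-1-oxopropan-2-yl]oxy}carbonyl)ethenyl]phenyl}tri(propan-2-yloxy)borate | [Li+].COC(=O)[C@@H](Cc1ccc(OCc2ccccc2)c(OCc2ccccc2)c1)OC(=O)/C(=C/c1ccc(OCc2ccccc2)c(OCc2ccccc2)c1)c1c([B-](OC(C)C)(OC(C)C)OC(C)C)ccc(OCc2ccccc2)c1OCc1ccccc1
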